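## Retrosynthetic overview
1. Target 18 comes from the bis(acetoxymethyl) ether 16. A lipase releases both ring A phenols at neutral pH in the last step.
2. Rings A and B are bought as arenes. Ring C is the only ring made, closed at C3–C4 by an enantioselective carbene-catalysed crossed benzoin of keto-aldehyde 15, which sets C3 as R.
3. 15 comes from forming the O1–C2 ether bond between phenol 14 (ring A) and α-chloroketone 11 (ring B).
4. 11 comes from the aryllithium of bromide 7 and chloro Weinreb amide 8. 7 comes from 1,3-dimethoxybenzene by ortho-lithiation/allylation, bromination and cross-metathesis.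
5. 14 comes from 2,4,6-trihydroxybenzaldehyde and bromomethyl acetate.

Assumption: the target is (3R) (OH > C4 > C2 > aryl), and the precatalyst, made from cis-1-amino-2-indanol, is used as the enantiomer that delivers this sense (attack on the open face of the enaminol with its OH next to the N-aryl group). The first batch is checked by chiral HPLC and ECD, and both antipodes of the precatalyst are equally available.

## Route

Step 1
Reactants: 1 1,3-dimethoxybenzene; 2 allyl bromide
Product: 4 2-allyl-1,3-dimethoxybenzene, via 2-lithio-1,3-dimethoxybenzene 3 (not isolated)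
Conditions: n-BuLi (1.1 equiv), THF, 0 °C → rt, 2 h; then 2 (1.3 equiv), −78 °C → rt
Reagents that add atoms: allyl bromide 2, C=CCBr
Why: Directed ortho-metalation followed by SN2 allylation: both methoxy groups steer n-BuLi to the C2–H they flank, the aryllithium displaces bromide cleanly, and allyl rather than prenyl is installed because a terminal alkene is inert in the bromination that follows.

Step 2
Reactants: 4 2-allyl-1,3-dimethoxybenzene
Product: 5 3-allyl-1-bromo-2,4-dimethoxybenzene
Conditions: NBS (1.0 equiv), MeCN, 0 °C, dark, 1 h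
Reagents that add atoms: N-bromosuccinimide, O=C1CCC(=O)N1Br
Why: Electrophilic aromatic bromination: the attacked carbon is para to one methoxy group and ortho to the other and is orders of magnitude more nucleophilic than the monosubstituted alkene, so one equivalent of NBS gives a single ring bromide (the two such positions are equivalent).

Step 3
Reactants: 5 3-allyl-1-bromo-2,4-dimethoxybenzene; 6 2-methylbut-2-ene
Product: 7 1-bromo-2,4-dimethoxy-3-(3-methylbut-2-en-1-yl)benzene
Conditions: second-generation Grubbs catalyst RuCl2(=CHPh)(PCy3)(SIMes) (2 mol %), 6/CH2Cl2 1:1, 40 °C, sealed tube, 12 h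
Reagents that add atoms: 2-methylbut-2-ene 6, CC=C(C)C
Why: Olefin cross-metathesis: the unhindered terminal alkene exchanges its CH2 terminus for the isopropylidene of 6 used in large excess, loss of gaseous propene drives the reaction, the trisubstituted product does not re-enter the cycle, and the aryl bromide and ethers are inert to the ruthenium carbene.

Step 4
Reactants: 7 1-bromo-2,4-dimethoxy-3-(3-methylbut-2-en-1-yl)benzene; 8 2-chloro-N-methoxy-N-methylacetamide
Product: 11 2-chloro-1-[2,4-dimethoxy-3-(3-methylbut-2-en-1-yl)phenyl]ethan-1-one, via aryllithium 9 (not isolated), via tetrahedral lithium adduct 10 (not isolated)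
Conditions: n-BuLi (1.05 equiv), THF, −78 °C, 20 min; 8 (1.2 equiv), −78 °C, 1 h; 1 M HCl, −78 °C → rt
Reagents that add atoms: 2-chloro-N-methoxy-N-methylacetamide 8, CON(C)C(=O)CCl
Why: Bromine–lithium exchange followed by Weinreb ketone synthesis: exchange at −78 °C outruns deprotonation of the benzylic-allylic CH2, the chelated tetrahedral adduct blocks a second addition until the cold acid quench, and the α-chloroketone is obtained without any electrophilic halogen that would attack the prenyl alkene.

Step 5
Reactants: 12 2,4,6-trihydroxybenzaldehyde; 13 bromomethyl acetate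
Product: 14 2,4-bis(acetoxymethoxy)-6-hydroxybenzaldehyde
Conditions: 13 (2.1 equiv), i-Pr2NEt (2.3 equiv), DMF, 0 °C → rt, 6 h
Reagents that add atoms: bromomethyl acetate 13, CC(=O)OCBr
Why: Williamson-type O-alkylation with a hard α-acyloxyalkyl halide (same selectivity pattern as chloromethyl methyl ether): the free 4-OH and one of the two equivalent ortho OH groups react at oxygen, while the last OH stays locked in its hydrogen bond to the formyl group and is kept for the coupling.

Step 6
Reactants: 14 2,4-bis(acetoxymethoxy)-6-hydroxybenzaldehyde; 11 2-chloro-1-[2,4-dimethoxy-3-(3-methylbut-2-en-1-yl)phenyl]ethan-1-one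
Product: 15 2,4-bis(acetoxymethoxy)-6-{2-[2,4-dimethoxy-3-(3-methylbut-2-en-1-yl)phenyl]-2-oxoethoxy}benzaldehyde
Conditions: K2CO3 (1.5 equiv), KI (10 mol %), dry DMF, 4 Å MS, 25 °C, 12 h
Reagents that add atoms: none
Why: Williamson ether synthesis (iodide-assisted SN2 at a phenacyl chloride): the activated halide reacts with the phenoxide already at room temperature, where aldol/dehydration to a 2-aroylbenzofuran (Rap–Stoermer reaction) and attack on the acetate esters are slow in a dry medium.

Step 7
Reactants: 15 keto-aldehyde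
Product: 16 (3R)-5,7-bis(acetoxymethoxy)-3-hydroxy-3-[2,4-dimethoxy-3-(3-methylbut-2-en-1-yl)phenyl]chroman-4-one
Conditions: enantiopure cis-2-(pentafluorophenyl)-5a,10b-dihydro-4H,6H-indeno[2,1-b][1,2,4]triazolo[4,3-d][1,4]oxazin-2-ium tetrafluoroborate (15 mol %, hand chosen so that (3R)-16 is formed), Et3N (15 mol %), toluene, 4 Å MS, Ar, 25 °C; AcOH quench; recrystallise (EtOAc/heptane) to ≥ 99 % ee
Reagents that add atoms: none
Why: Enantioselective N-heterocyclic-carbene-catalysed intramolecular crossed benzoin reaction: the chiral triazolylidene turns the formyl carbon into an acyl-anion equivalent with one face walled off by the indane, the tethered ketone is attacked on a single face through a six-membered hydrogen-bonded transition state, which forms ring C and the C3–C4 bond and sets C3 as R, while the weak base and electron-poor N-aryl group suppress enolisation and the prenyl alkene and acetal esters are spectators.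

Step 8
Reactants: 16 (3R)-bis(acetoxymethyl) ether
Product: 18 (3R)-3,5,7-trihydroxy-3-[2,4-dimethoxy-3-(3-methylbut-2-en-1-yl)phenyl]chroman-4-one (CNP0269650.1), via bis(hemiformal) 17 (not isolated)
Conditions: lipase (immobilised Candida antarctica lipase B, 50 wt %), n-BuOH (10 equiv), MTBE, 30 °C, 24 h; filter, concentrate, short silica column
Reagents that add atoms: none
Why: Lipase-catalysed transesterification (serine-hydrolase acyl transfer to butanol) of the two primary acetates unmasks hemiformals that collapse spontaneously to the phenols, so both ring A hydroxyls are released at neutral pH without the acid that would dehydrate the tertiary benzylic ketol to the isoflavone, the base that could trigger α-ketol rearrangement or the hydrogenolysis that would saturate the prenyl group, and C3 is untouched.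

## Compound list
1 | 1,3-dimethoxybenzene | COc1cccc(OC)c1 | starting material
2 | allyl bromide | C=CCBr | starting material
3 | 2-lithio-1,3-dimethoxybenzene (not isolated) | COc1cccc(OC)c1[Li] | intermediate
4 | 2-allyl-1,3-dimethoxybenzene | COc1cccc(OC)c1CC=C | intermediate
5 | 3-allyl-1-bromo-2,4-dimethoxybenzene | COc1ccc(Br)c(OC)c1CC=C | intermediate
6 | 2-methylbut-2-ene | CC=C(C)C | starting material
7 | 1-bromo-2,4-dimethoxy-3-(3-methylbut-2-en-1-yl)benzene | COc1ccc(Br)c(OC)c1CC=C(C)C | intermediate
8 | 2-chloro-N-methoxy-N-methylacetamide | CON(C)C(=O)CCl | starting material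
9 | [2,4-dimethoxy-3-(3-methylbut-2-en-1-yl)phenyl]lithium (not isolated) | COc1ccc([Li])c(OC)c1CC=C(C)C | intermediate
10 | lithium 2-chloro-1-aryl-1-[methoxy(methyl)amino]ethan-1-olate, chelated tetrahedral adduct (transient, racemic; its sp3 carbon returns to a carbonyl on quench; not isolated) | COc1ccc(C(CCl)(O[Li])N(C)OC)c(OC)c1CC=C(C)C | intermediate
11 | 2-chloro-1-[2,4-dimethoxy-3-(3-methylbut-2-en-1-yl)phenyl]ethan-1-one | COc1ccc(C(=O)CCl)c(OC)c1CC=C(C)C | intermediate
12 | 2,4,6-trihydroxybenzaldehyde | O=Cc1c(O)cc(O)cc1O | starting material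
13 | bromomethyl acetate | CC(=O)OCBr | starting material
14 | 2,4-bis(acetoxymethoxy)-6-hydroxybenzaldehyde | O=Cc1c(O)cc(OCOC(C)=O)cc1OCOC(C)=O | intermediate
15 | 2,4-bis(acetoxymethoxy)-6-{2-[2,4-dimethoxy-3-(3-methylbut-2-en-1-yl)phenyl]-2-oxoethoxy}benzaldehyde | COc1ccc(C(=O)COc2cc(OCOC(C)=O)cc(OCOC(C)=O)c2C=O)c(OC)c1CC=C(C)C | intermediate
16 | (3R)-5,7-bis(acetoxymethoxy)-3-hydroxy-3-[2,4-dimethoxy-3-(3-methylbut-2-en-1-yl)phenyl]chroman-4-one | COc1ccc([C@@]2(O)COc3cc(OCOC(C)=O)cc(OCOC(C)=O)c3C2=O)c(OC)c1CC=C(C)C | intermediate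
17 | (3R)-3-hydroxy-5,7-bis(hydroxymethoxy)-3-[2,4-dimethoxy-3-(3-methylbut-2-en-1-yl)phenyl]chroman-4-one (not isolated) | COc1ccc([C@@]2(O)COc3cc(OCO)cc(OCO)c3C2=O)c(OC)c1CC=C(C)C | intermediate
18 | (3R)-3,5,7-trihydroxy-3-[2,4-dimethoxy-3-(3-methylbut-2-en-1-yl)phenyl]chroman-4-one (CNP0269650.1) | COc1ccc([C@@]2(O)COc3cc(O)cc(O)c3C2=O)c(OC)c1CC=C(C)C | target

## Step count and risks
Total steps: 8. Longest linear sequence: 7 (steps 1, 2, 3, 4, 6, 7, 8). Step 5 is a one-step side branch.

**Step 7 (most likely to fail).**
- Failure mode: the formyl group sits between two alkoxy groups on an electron-rich ring, and the ketone is electron-rich and ortho-substituted. The bulky chiral carbene may therefore react slowly or give insufficient ee.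
- Fallback: it sets out from 15 and comes back at 16, and makes the C3–O bond, not the C3–C4 bond, the stereodefining event.
- Ring C is first closed with the small achiral carbene from 2-(pentafluorophenyl)-6,7-dihydro-5H-pyrrolo[2,1-c][1,2,4]triazol-2-ium tetrafluoroborate and Et3N, giving the racemic ketol F1.
- Catalytic p-TsOH in toluene at 60 °C dehydrates it to the flat 5,7-bis(acetoxymethoxy)-2',4'-dimethoxy-3'-prenylisoflavone F2.
- 1,4-Hydrosilylation with Et3SiH and RhCl(PPh3)3 (2 mol %, toluene, 60 °C) gives the 4-(triethylsilyloxy)isoflav-3-ene F3.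
- Asymmetric Rubottom-type oxygen transfer follows, using chloro[N,N'-bis(3,5-di-tert-butylsalicylidene)cyclohexane-1,2-diaminato]manganese (trivalent manganese, 5 mol %; the antipode giving R is picked in a test run, both are sold), PhIO and 4-phenylpyridine N-oxide in CH2Cl2 at 0 °C.
- This oxidant attacks the electron-rich conjugated chromene-type enol ether far faster than the isolated prenyl alkene. After silyl migration it gives the (3R)-3-O-triethylsilyl ether F4, and Et3N·3HF in THF then releases 16.

**Step 8.**
- Failure mode: the 5-O-acetoxymethyl group is peri to the C4 carbonyl and close to the C3 aryl group, so the lipase may stop after the exposed 7-O group.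
- Fallback: it sets out from 16 and comes back at 18.
- The same lipase alcoholysis is run only as far as it goes easily. It passes through the 7-O-hemiformal F5 and gives the (3R)-5-(acetoxymethoxy)-3,7-dihydroxy compound F6.
- The remaining group is then removed by chelation rather than by acyl transfer. MgBr2·OEt2 (3 equiv, CH2Cl2/Et2O, 0 °C) binds between the C4 carbonyl and O5, bromide attacks the acetal CH2, and aqueous NH4Cl liberates 18.

**Step 6.**
- Failure mode: carbonate base can push 15 on to the 2-aroylbenzofuran or nibble at the acetates.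
- Fallback: it sets out from 11 and comes back at 15, and forms the same O–CH2 bond without base.
- HCO2Na in aqueous EtOH at reflux displaces chloride to give the formate ester F7. This is hydrolysed in the same pot to the α-hydroxy ketone 2-hydroxy-1-[2,4-dimethoxy-3-(3-methylbut-2-en-1-yl)phenyl]ethan-1-one F8.
- Mitsunobu etherification of F8 with phenol 14 (PPh3, DIAD, THF, 0 °C → rt) then gives 15 under neutral conditions.

## Further compounds
F1 | step 7 | racemic 5,7-bis(acetoxymethoxy)-3-hydroxy-3-[2,4-dimethoxy-3-(3-methylbut-2-en-1-yl)phenyl]chroman-4-one | COc1ccc(C2(O)COc3cc(OCOC(C)=O)cc(OCOC(C)=O)c3C2=O)c(OC)c1CC=C(C)C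
F2 | step 7 | 5,7-bis(acetoxymethoxy)-2',4'-dimethoxy-3'-prenylisoflavone | COc1ccc(-c2coc3cc(OCOC(C)=O)cc(OCOC(C)=O)c3c2=O)c(OC)c1CC=C(C)C
F3 | step 7 | 5,7-bis(acetoxymethoxy)-3-[2,4-dimethoxy-3-(3-methylbut-2-en-1-yl)phenyl]-4-(triethylsilyloxy)-2H-chromene | COc1ccc(C2=C(O[Si](CC)(CC)CC)c3c(OCOC(C)=O)cc(OCOC(C)=O)cc3OC2)c(OC)c1CC=C(C)C
F4 | step 7 | (3R)-5,7-bis(acetoxymethoxy)-3-(triethylsilyloxy)-3-[2,4-dimethoxy-3-(3-methylbut-2-en-1-yl)phenyl]chroman-4-one | COc1ccc([C@@]2(O[Si](CC)(CC)CC)COc3cc(OCOC(C)=O)cc(OCOC(C)=O)c3C2=O)c(OC)c1CC=C(C)C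
F5 | step 8 | (3R)-5-(acetoxymethoxy)-3-hydroxy-7-(hydroxymethoxy)-3-[2,4-dimethoxy-3-(3-methylbut-2-en-1-yl)phenyl]chroman-4-one | COc1ccc([C@@]2(O)COc3cc(OCO)cc(OCOC(C)=O)c3C2=O)c(OC)c1CC=C(C)C
F6 | step 8 | (3R)-5-(acetoxymethoxy)-3,7-dihydroxy-3-[2,4-dimethoxy-3-(3-methylbut-2-en-1-yl)phenyl]chroman-4-one | COc1ccc([C@@]2(O)COc3cc(O)cc(OCOC(C)=O)c3C2=O)c(OC)c1CC=C(C)C
F7 | step 6 | 2-[2,4-dimethoxy-3-(3-methylbut-2-en-1-yl)phenyl]-2-oxoethyl formate | COc1ccc(C(=O)COC=O)c(OC)c1CC=C(C)C
F8 | step 6 | 2-hydroxy-1-[2,4-dimethoxy-3-(3-methylbut-2-en-1-yl)phenyl]ethan-1-one | COc1ccc(C(=O)CO)c(OC)c1CC=C(C)C
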